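**Strategy.** Everything rests on cutting C9–C1 and C8–C7, the two carbocycle bonds that flank the trans ring-fusion edge C8–C9 shared by the oxolane (O, C10, C9, C8, C11) and the nine-membered ring (C1–C9); this edge is the C=C bond of 2(5H)-furanone. In one flask, a copper-catalysed asymmetric conjugate addition of an alkenylalane (C1–C4 as a silylated 1,4-enyne) sets C9, and the enolate is alkylated anti at C8 by a ketal-masked 3-oxobutyl iodide (C5–C7). The precursors are thus three achiral pieces. The lactone carbonyl later becomes quaternary C11, and a C4–C5 Nozaki–Hiyama–Kishi closure forms the nine-membered ring last.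

Key step: step 3

Atom labels used throughout: C1 exocyclic-methylene carbon, C2, C3=C4, C5 carbinol carbon, C6, C7, C8 and C9 ring fusion, C10 ring OCH2, C11 quaternary ether carbon, C12–C15 dienyl chain, C16 acyloxymethyl carbon.

Assumption: the copper–phosphoramidite catalyst is taken to discriminate the faces of 2(5H)-furanone in the same sense as those of cyclic enones, which calls for the (R,S,S) ligand; if the simple conjugate adduct proves to be (S), the antipodal ligand is used.

## Route

Step 1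
Reactants: 1 ethynyltrimethylsilane; 2 2,3-dibromoprop-1-ene
Product: 4 (4-bromopent-4-en-1-yn-1-yl)trimethylsilane, via alkynylmagnesium bromide 3 (not isolated)
Conditions: 1, EtMgBr, THF, 0 °C → rt; then 2, CuI (5 mol%), THF, rt → 45 °C
Reagents that add atoms: none
Why: Copper-catalysed allylic substitution of the alkynyl Grignard reagent on the allylic bromide of 2 (SN2 and SN2' give the same product) leaves the vinylic bromide untouched.

Step 2
Reactants: 5 2-(2-bromoethyl)-2-methyl-1,3-dioxolane
Product: 6 2-(2-iodoethyl)-2-methyl-1,3-dioxolane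
Conditions: NaI, NaHCO3 (cat.), acetone, reflux, dark
Reagents that add atoms: sodium iodide, [Na+].[I-]
Why: Finkelstein exchange at the unhindered primary carbon is driven by precipitation of NaBr in acetone and provides the more reactive electrophile needed for the enolate alkylation.

Step 3
Reactants: 4 (4-bromopent-4-en-1-yn-1-yl)trimethylsilane; 7 furan-2(5H)-one; 6 2-(2-iodoethyl)-2-methyl-1,3-dioxolane
Product: 12 (3S,4R)-3-[2-(2-methyl-1,3-dioxolan-2-yl)ethyl]-4-[5-(trimethylsilyl)pent-1-en-4-yn-2-yl]oxolan-2-one, via alkenyllithium 8 (not isolated), via alkenylalane 9 (not isolated), via aluminium enolate 10 (not isolated), via lithium aluminate 11 (not isolated)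
Conditions: 4, t-BuLi (2 equiv), Et2O, −78 °C; i-Bu2AlCl, −78 → −30 °C; Cu(OTf)2 (5 mol%), (R)-BINOL-derived N,N-bis[(S)-1-phenylethyl]phosphoramidite (10 mol%), slow addition of 7, Et2O/THF, −30 °C; MeLi, −30 °C; 6 (3 equiv), DMPU, −30 → 0 °C; aq. KNa tartrate
Reagents that add atoms: none
Why: Proposed new method: Bromine–lithium exchange and transmetalation give alkenylalane 9, whose alkenyl group passes to a chiral monovalent copper–phosphoramidite complex (formed in the flask by reduction of Cu(OTf)2) that adds to the β-carbon C9 of aluminium-activated 7 and releases aluminium enolate 10; MeLi turns 10 into the more nucleophilic aluminate 11, which is C-alkylated by 6 in an SN2 reaction. The closest known reaction types are the copper-catalysed asymmetric conjugate addition of alkenylalanes to cyclic enones and unsaturated lactams and the tandem conjugate addition–enolate alkylation of butenolides, whose union on the parent butenolide has not been shown. No ring is closed. C9 is set by the ligand on copper, which discriminates the two faces of the planar furanone, and C8 is set by the substrate, because the electrophile approaches the flat five-membered enolate on the face opposite the new C9 alkenyl group and so gives the trans lactone. The step needs alkenyl rather than isobutyl transfer, 1,4- rather than 1,2-addition and C- rather than O-alkylation: the sp2 group migrates faster from aluminium to copper, the soft copper nucleophile secures 1,4-addition, slow addition of 7 keeps the enolate from adding to unreacted 7, and the soft iodide with DMPU favours C-alkylation.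

Step 4
Reactants: 13 (tributylstannyl)methanol
Product: 14 tributyl[(1-ethoxyethoxy)methyl]stannane
Conditions: ethyl vinyl ether, PPTS (cat.), CH2Cl2, 0 °C → rt
Reagents that add atoms: ethyl vinyl ether, C=COCC
Why: Acid-catalysed addition of the primary alcohol to the enol ether gives the mixed acetal (acetal protection), whose new acetal carbon forms as both configurations without consequence because the group is removed in step 9.

Step 5
Reactants: 12 (3S,4R)-3-[2-(2-methyl-1,3-dioxolan-2-yl)ethyl]-4-[5-(trimethylsilyl)pent-1-en-4-yn-2-yl]oxolan-2-one; 14 tributyl[(1-ethoxyethoxy)methyl]stannane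
Product: 16 (3S,4R)-2-[(1-ethoxyethoxy)methyl]-3-[2-(2-methyl-1,3-dioxolan-2-yl)ethyl]-4-[5-(trimethylsilyl)pent-1-en-4-yn-2-yl]oxolan-2-ol (both anomers), via alkoxymethyllithium 15 (not isolated)
Conditions: 14, n-BuLi, THF, −78 °C; then 12, −78 °C; aq. NH4Cl
Reagents that add atoms: none
Why: Tin–lithium exchange gives the α-alkoxymethyllithium 15, which adds once to the lactone carbonyl because the tetrahedral lithium lactolate persists at −78 °C (addition of an organolithium to a lactone); C8 and C9 are untouched and the hemiketal carbon forms as an anomeric mixture that is levelled in step 6.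

Step 6
Reactants: 16 lactol from step 5
Product: 17 (3S,4R)-1-(1-ethoxyethoxy)-5-methylidene-3-[2-(2-methyl-1,3-dioxolan-2-yl)ethyl]-4-[(triethylsilyloxy)methyl]-8-(trimethylsilyl)oct-7-yn-2-one
Conditions: Et3SiCl, imidazole, DMAP (cat.), CH2Cl2, 0 °C
Reagents that add atoms: chlorotriethylsilane, CC[Si](CC)(CC)Cl
Why: Ring–chain tautomerism of the γ-hydroxy ketone lets the unhindered primary hydroxyl be silylated much faster than the tertiary hemiketal hydroxyl (silyl ether formation), which locks the open-chain ketone for olefination.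

Step 7
Reactants: 18 5-bromo-2-methylpent-2-ene
Product: 19 (4-methylpent-3-en-1-yl)triphenylphosphonium bromide
Conditions: PPh3, MeCN, reflux
Reagents that add atoms: triphenylphosphine, c1ccc(cc1)P(c1ccccc1)c1ccccc1
Why: SN2 quaternisation of triphenylphosphine by the primary bromide gives the phosphonium salt for the Wittig reaction.

Step 8
Reactants: 17 open-chain ketone from step 6; 19 (4-methylpent-3-en-1-yl)triphenylphosphonium bromide
Product: 21 [(2R,3S,4Z)-4-[(1-ethoxyethoxy)methyl]-8-methyl-3-[2-(2-methyl-1,3-dioxolan-2-yl)ethyl]-2-[5-(trimethylsilyl)pent-1-en-4-yn-2-yl]nona-4,7-dien-1-yl]oxy(triethyl)silane, via ylide 20 (not isolated)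
Conditions: 19, NaN(SiMe3)2, THF, 0 °C; then 17, −78 °C → rt
Reagents that add atoms: none
Why: Wittig olefination with the unstabilised ylide 20, which for α-alkoxy ketones is known to give mainly the (Z)-trisubstituted allylic ether (alkoxymethyl cis to the new chain); addition to the activated ketone at −78 °C should outrun enolisation at the methine C8, and the alkene geometry does not bear on the later C11 configuration.

Step 9
Reactants: 21 triene from step 8
Product: 22 (5S,6Z)-5-[(2R)-1-hydroxy-3-methylidene-6-(trimethylsilyl)hex-5-yn-2-yl]-6-(hydroxymethyl)-10-methylundeca-6,9-dien-2-one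
Conditions: 1 M HCl, THF, 0 °C → rt
Reagents that add atoms: water, O
Why: Dilute aqueous acid hydrolyses the triethylsilyl ether, the ethoxyethyl acetal and the dioxolane in one operation (acetal hydrolysis), while the alkenes and the silylalkyne are inert, so the ketone is unveiled before any acid-sensitive dienyl ether exists.

Step 10
Reactants: 22 keto diol from step 9
Product: 24 4-[(2R,3S,4R)-2-[(1R)-1-hydroxy-4-methylpent-3-en-1-yl]-2-(hydroxymethyl)-4-[5-(trimethylsilyl)pent-1-en-4-yn-2-yl]oxolan-3-yl]butan-2-one, via epoxy alcohol 23 (not isolated)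
Conditions: Ti(OiPr)4 (1.2 equiv), L-(+)-diethyl tartrate, t-BuOOH, 4 Å MS, CH2Cl2, −25 °C; then CSA (cat.), 0 °C
Reagents that add atoms: tert-butyl hydroperoxide, CC(C)(C)OO
Why: Katsuki–Sharpless asymmetric epoxidation with the L-(+)-tartrate complex delivers oxygen to the face of C11=C12 that makes C11 (S) in 23 whatever the alkene geometry (reagent control), and the C10 hydroxyl then opens the epoxide at the tertiary carbon C11 with inversion in a 5-exo-tet etherification, which sets (11R) with the hydroxymethyl group cis to the C7 arm and leaves a C12 carbinol that is removed in step 14.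

Step 11
Reactants: 24 oxolane diol from step 10; 25 octadecanoyl chloride
Product: 26 [(2R,3S,4R)-2-[(1R)-1-hydroxy-4-methylpent-3-en-1-yl]-3-(3-oxobutyl)-4-[5-(trimethylsilyl)pent-1-en-4-yn-2-yl]oxolan-2-yl]methyl octadecanoate
Conditions: 25 (1.05 equiv), 2,4,6-collidine, CH2Cl2, −40 → 0 °C
Reagents that add atoms: none
Why: Esterification with the acid chloride and a hindered pyridine base at low temperature is selective for the primary hydroxyl over the secondary C12 hydroxyl, which is flanked by the quaternary C11.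

Step 12
Reactants: 26 stearate from step 11
Product: 27 [(2R,3S,4R)-2-[(1R)-1-hydroxy-4-methylpent-3-en-1-yl]-4-(5-iodopent-1-en-4-yn-2-yl)-3-(3-oxobutyl)oxolan-2-yl]methyl octadecanoate
Conditions: NIS (1.1 equiv), AgNO3 (10 mol%), acetone, 0 °C → rt, dark
Reagents that add atoms: N-iodosuccinimide, O=C1CCC(=O)N1I
Why: Silver-catalysed iododesilylation of the trimethylsilylalkyne proceeds through a silver acetylide and is faster than attack of the iodinating agent on the isolated alkenes, and it needs no base that would touch the ester.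

Step 13
Reactants: 27 iodoalkyne from step 12
Product: 28 [(2R,3S,4R)-2-[(1R)-1-hydroxy-4-methylpent-3-en-1-yl]-4-[(4Z)-5-iodopenta-1,4-dien-2-yl]-3-(3-oxobutyl)oxolan-2-yl]methyl octadecanoate
Conditions: KO2CN=NCO2K, AcOH (slow addition), pyridine, MeOH, rt
Reagents that add atoms: none
Why: Diimide generated from dipotassium azodicarboxylate and acetic acid transfers two hydrogens syn to the iodoalkyne (cis-selective diimide reduction) to give the (Z)-iodoalkene, and this diimide source, unlike sulfonyl hydrazides, cannot condense with the methyl ketone.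

Step 14
Reactants: 28 (Z)-iodoalkene from step 13
Product: 30 [(2R,3S,4R)-4-[(4Z)-5-iodopenta-1,4-dien-2-yl]-2-[(1E)-4-methylpenta-1,3-dien-1-yl]-3-(3-oxobutyl)oxolan-2-yl]methyl octadecanoate, via sulfamate salt 29 (not isolated)
Conditions: MeO2CN(−)SO2N(+)Et3, toluene, 50 °C
Reagents that add atoms: none
Why: Burgess dehydration, in which the secondary alcohol forms sulfamate 29 and this undergoes thermal syn elimination; C11 carries no hydrogen, so only the allylic hydrogens at C13 can be lost and the conjugated (E)-diene should result.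

Step 15
Reactants: 30 keto iodide from step 14
Product: 32 target CNP0274030.1 [(3Z,5S,8S,9R,11R,12E) in the atom labels above], via alkenylchromium dichloride 31 (not isolated)
Conditions: CrCl2 (10 equiv), NiCl2 (0.1 equiv), DMSO/THF, rt, 2 mM, slow addition
Reagents that add atoms: none
Why: Nozaki–Hiyama–Kishi reaction, in which zerovalent nickel inserts into the C–I bond, transmetalation gives the (Z)-alkenylchromium 31 with retention, and its intramolecular addition to the C5 ketone closes the nine-membered ring without touching ester, diene or exocyclic alkene; C5 is set under substrate control by the conformation of the trans-fused bicyclic transition state, the (5S) alcohol being the intended product and its epimer separable.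

## Compound list

1 | ethynyltrimethylsilane | C#C[Si](C)(C)C | starting material
2 | 2,3-dibromoprop-1-ene | C=C(Br)CBr | starting material
3 | [(trimethylsilyl)ethynyl]magnesium bromide | C[Si](C)(C)C#C[Mg]Br | intermediate
4 | (4-bromopent-4-en-1-yn-1-yl)trimethylsilane | C=C(Br)CC#C[Si](C)(C)C | intermediate
5 | 2-(2-bromoethyl)-2-methyl-1,3-dioxolane | CC1(CCBr)OCCO1 | starting material
6 | 2-(2-iodoethyl)-2-methyl-1,3-dioxolane | CC1(CCI)OCCO1 | intermediate
7 | furan-2(5H)-one | O=C1OCC=C1 | starting material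
8 | [5-(trimethylsilyl)pent-1-en-4-yn-2-yl]lithium | [Li]C(=C)CC#C[Si](C)(C)C | intermediate
9 | diisobutyl[5-(trimethylsilyl)pent-1-en-4-yn-2-yl]aluminium | CC(C)C[Al](CC(C)C)C(=C)CC#C[Si](C)(C)C | intermediate
10 | diisobutylaluminium enolate of (4R)-4-[5-(trimethylsilyl)pent-1-en-4-yn-2-yl]oxolan-2-one | CC(C)C[Al](CC(C)C)OC1=C[C@@H](CO1)C(=C)CC#C[Si](C)(C)C | intermediate
11 | lithium diisobutyl(methyl)aluminate of the same enolate | [Li+].CC(C)C[Al-](C)(CC(C)C)OC1=C[C@@H](CO1)C(=C)CC#C[Si](C)(C)C | intermediate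
12 | (3S,4R)-3-[2-(2-methyl-1,3-dioxolan-2-yl)ethyl]-4-[5-(trimethylsilyl)pent-1-en-4-yn-2-yl]oxolan-2-one | O=C1OC[C@@H](C(=C)CC#C[Si](C)(C)C)[C@@H]1CCC2(C)OCCO2 | intermediate
13 | (tributylstannyl)methanol | CCCC[Sn](CCCC)(CCCC)CO | starting material
14 | tributyl[(1-ethoxyethoxy)methyl]stannane | CCCC[Sn](CCCC)(CCCC)COC(C)OCC | intermediate
15 | [(1-ethoxyethoxy)methyl]lithium | [Li]COC(C)OCC | intermediate
16 | (3S,4R)-2-[(1-ethoxyethoxy)methyl]-3-[2-(2-methyl-1,3-dioxolan-2-yl)ethyl]-4-[5-(trimethylsilyl)pent-1-en-4-yn-2-yl]oxolan-2-ol (mixture at the hemiketal and acetal carbons) | OC1(COC(C)OCC)OC[C@@H](C(=C)CC#C[Si](C)(C)C)[C@@H]1CCC2(C)OCCO2 | intermediate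
17 | (3S,4R)-1-(1-ethoxyethoxy)-5-methylidene-3-[2-(2-methyl-1,3-dioxolan-2-yl)ethyl]-4-[(triethylsilyloxy)methyl]-8-(trimethylsilyl)oct-7-yn-2-one | CC[Si](CC)(CC)OC[C@@H](C(=C)CC#C[Si](C)(C)C)[C@H](CCC1(C)OCCO1)C(=O)COC(C)OCC | intermediate
18 | 5-bromo-2-methylpent-2-ene | CC(C)=CCCBr | starting material
19 | (4-methylpent-3-en-1-yl)triphenylphosphonium bromide | CC(C)=CCC[P+](c1ccccc1)(c1ccccc1)c1ccccc1.[Br-] | intermediate
20 | (4-methylpent-3-en-1-ylidene)triphenylphosphorane | CC(C)=CCC=P(c1ccccc1)(c1ccccc1)c1ccccc1 | intermediate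
21 | [(2R,3S,4Z)-4-[(1-ethoxyethoxy)methyl]-8-methyl-3-[2-(2-methyl-1,3-dioxolan-2-yl)ethyl]-2-[5-(trimethylsilyl)pent-1-en-4-yn-2-yl]nona-4,7-dien-1-yl]oxy(triethyl)silane | CC[Si](CC)(CC)OC[C@@H](C(=C)CC#C[Si](C)(C)C)[C@H](CCC1(C)OCCO1)/C(COC(C)OCC)=C/CC=C(C)C | intermediate
22 | (5S,6Z)-5-[(2R)-1-hydroxy-3-methylidene-6-(trimethylsilyl)hex-5-yn-2-yl]-6-(hydroxymethyl)-10-methylundeca-6,9-dien-2-one | OC[C@@H](C(=C)CC#C[Si](C)(C)C)[C@H](CCC(C)=O)/C(CO)=C/CC=C(C)C | intermediate
23 | (5S,6R)-6-(hydroxymethyl)-5-[(2S,3R)-2-(hydroxymethyl)-3-(3-methylbut-2-en-1-yl)oxiran-2-yl]-7-methylidene-10-(trimethylsilyl)dec-9-yn-2-one | OC[C@@H](C(=C)CC#C[Si](C)(C)C)[C@H](CCC(C)=O)[C@@]1(CO)O[C@@H]1CC=C(C)C | intermediate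
24 | 4-[(2R,3S,4R)-2-[(1R)-1-hydroxy-4-methylpent-3-en-1-yl]-2-(hydroxymethyl)-4-[5-(trimethylsilyl)pent-1-en-4-yn-2-yl]oxolan-3-yl]butan-2-one | CC(=O)CC[C@H]1[C@H](C(=C)CC#C[Si](C)(C)C)CO[C@@]1([C@H](O)CC=C(C)C)CO | intermediate
25 | octadecanoyl chloride | CCCCCCCCCCCCCCCCCC(Cl)=O | starting material
26 | [(2R,3S,4R)-2-[(1R)-1-hydroxy-4-methylpent-3-en-1-yl]-3-(3-oxobutyl)-4-[5-(trimethylsilyl)pent-1-en-4-yn-2-yl]oxolan-2-yl]methyl octadecanoate | CC(=O)CC[C@H]1[C@H](C(=C)CC#C[Si](C)(C)C)CO[C@@]1([C@H](O)CC=C(C)C)COC(=O)CCCCCCCCCCCCCCCCC | intermediate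
27 | [(2R,3S,4R)-2-[(1R)-1-hydroxy-4-methylpent-3-en-1-yl]-4-(5-iodopent-1-en-4-yn-2-yl)-3-(3-oxobutyl)oxolan-2-yl]methyl octadecanoate | CC(=O)CC[C@H]1[C@H](C(=C)CC#CI)CO[C@@]1([C@H](O)CC=C(C)C)COC(=O)CCCCCCCCCCCCCCCCC | intermediate
28 | [(2R,3S,4R)-2-[(1R)-1-hydroxy-4-methylpent-3-en-1-yl]-4-[(4Z)-5-iodopenta-1,4-dien-2-yl]-3-(3-oxobutyl)oxolan-2-yl]methyl octadecanoate | CC(=O)CC[C@H]1[C@H](C(=C)C/C=C\I)CO[C@@]1([C@H](O)CC=C(C)C)COC(=O)CCCCCCCCCCCCCCCCC | intermediate
29 | triethylammonium salt of the C12 O-sulfonyl-N-(methoxycarbonyl)amide (sulfamate ester) of 28 | CC(=O)CC[C@H]1[C@H](C(=C)C/C=C\I)CO[C@@]1([C@H](OS(=O)(=O)[N-]C(=O)OC)CC=C(C)C)COC(=O)CCCCCCCCCCCCCCCCC.CC[NH+](CC)CC | intermediate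
30 | [(2R,3S,4R)-4-[(4Z)-5-iodopenta-1,4-dien-2-yl]-2-[(1E)-4-methylpenta-1,3-dien-1-yl]-3-(3-oxobutyl)oxolan-2-yl]methyl octadecanoate | CC(=O)CC[C@H]1[C@H](C(=C)C/C=C\I)CO[C@@]1(/C=C/C=C(C)C)COC(=O)CCCCCCCCCCCCCCCCC | intermediate
31 | (Z)-alkenylchromium dichloride derived from 30 (chromium in place of iodine at C4) | CC(=O)CC[C@H]1[C@H](C(=C)C/C=C\[Cr](Cl)Cl)CO[C@@]1(/C=C/C=C(C)C)COC(=O)CCCCCCCCCCCCCCCCC | intermediate
32 | CNP0274030.1: (3Z,5S,8S,9R,11R,12E)-configured nine-membered carbocycle trans-fused to the oxolane, with C1 methylidene, C5 hydroxyl and methyl, C11 dienyl and C16 octadecanoate | C=C1C/C=C\[C@@](C)(O)CC[C@H]2[C@H]1CO[C@@]2(/C=C/C=C(C)C)COC(=O)CCCCCCCCCCCCCCCCC | target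

## Step count and risks

Total step count: 15. Longest linear sequence: 12 steps (1, 3, 5, 6, 8, 9, 10, 11, 12, 13, 14, 15).

**Step 3 (carries the label).** What may go wrong: poor enantioface discrimination on the small lactone, oligomerisation through Michael addition of the enolate to unreacted furanone, and slow C-alkylation of the aluminate by the unactivated iodide with proton exchange that erodes the trans selectivity or leads to double alkylation. Fallback with known chemistry, setting out from 4 and 7 and returning at 12: bromoenyne 4 would be lithiated as in step 3 and quenched with 2-isopropoxy-4,4,5,5-tetramethyl-1,3,2-dioxaborolane to give 4,4,5,5-tetramethyl-2-[5-(trimethylsilyl)pent-1-en-4-yn-2-yl]-1,3,2-dioxaborolane F1. Rhodium-catalysed asymmetric 1,4-addition of this boronate to 7 ([Rh(OH)(cod)]2, the BINAP antipode that leads to the (R) adduct, dioxane/H2O, 50 °C) would give (4R)-4-[5-(trimethylsilyl)pent-1-en-4-yn-2-yl]oxolan-2-one F2. Deprotonation with LiN(iPr)2 (THF, −78 °C) and alkylation with 6 in the presence of DMPU, anti to the C9 substituent, would then give 12.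

**Step 15.** What may go wrong: carbonyl addition of the alkenylchromium to the hindered methyl ketone may be slower than its protonation, and the facial approach at C5 may be unselective or favour the wrong epimer. Fallback, setting out from 24 and returning at 32: the primary hydroxyl of 24 would be silylated (t-BuMe2SiCl, imidazole) to give the silyl ether F3. The alkyne would be converted as in steps 12 and 13 into the iodoalkyne F4 and the (Z)-iodoalkene F5, and the C12 hydroxyl eliminated as in step 14 to give the ester-free diene F6. Iodine–lithium exchange (t-BuLi, 2 equiv, Et2O/THF, −78 °C) with intramolecular addition of the alkenyllithium to the C5 ketone (anionic Barbier-type cyclisation) would give the nine-membered carbinol F7. Desilylation (Bu4NF, THF) would give the diol F8, and selective acylation of its primary hydroxyl with 25 (collidine, CH2Cl2) would give 32.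

**Step 10.** What may go wrong: mismatched double stereodifferentiation with the C8 stereocentre, or binding of the second hydroxyl to titanium, may lower the facial selectivity at C11, and the epoxide may open intermolecularly. Fallback, setting out from 22 and returning at 30: iodoetherification of 22 (NIS, MeCN, −20 °C) would close the oxolane by 5-exo attack of the C10 hydroxyl on C11 and place iodine at C12, giving the iodo ether F9. C11 is then set by the substrate, the bulky iodonium-bearing carbon being expected anti to the C7 arm. Acylation with 25 as in step 11 would give the stearate F10, elimination of HI (DBU, toluene, 60 °C) the dienyl silylalkyne F11, and iododesilylation as in step 12 the iodoalkyne F12. Diimide reduction as in step 13 would return to 30.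

## Further compounds

F1 | step 3 | 4,4,5,5-tetramethyl-2-[5-(trimethylsilyl)pent-1-en-4-yn-2-yl]-1,3,2-dioxaborolane | CC1(C)OB(OC1(C)C)C(=C)CC#C[Si](C)(C)C
F2 | step 3 | (4R)-4-[5-(trimethylsilyl)pent-1-en-4-yn-2-yl]oxolan-2-one | O=C1C[C@@H](CO1)C(=C)CC#C[Si](C)(C)C
F3 | step 15 | 4-[(2R,3S,4R)-2-[(tert-butyldimethylsilyloxy)methyl]-2-[(1R)-1-hydroxy-4-methylpent-3-en-1-yl]-4-[5-(trimethylsilyl)pent-1-en-4-yn-2-yl]oxolan-3-yl]butan-2-one | CC(=O)CC[C@H]1[C@H](C(=C)CC#C[Si](C)(C)C)CO[C@@]1([C@H](O)CC=C(C)C)CO[Si](C)(C)C(C)(C)C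
F4 | step 15 | 4-[(2R,3S,4R)-2-[(tert-butyldimethylsilyloxy)methyl]-2-[(1R)-1-hydroxy-4-methylpent-3-en-1-yl]-4-(5-iodopent-1-en-4-yn-2-yl)oxolan-3-yl]butan-2-one | CC(=O)CC[C@H]1[C@H](C(=C)CC#CI)CO[C@@]1([C@H](O)CC=C(C)C)CO[Si](C)(C)C(C)(C)C
F5 | step 15 | 4-[(2R,3S,4R)-2-[(tert-butyldimethylsilyloxy)methyl]-2-[(1R)-1-hydroxy-4-methylpent-3-en-1-yl]-4-[(4Z)-5-iodopenta-1,4-dien-2-yl]oxolan-3-yl]butan-2-one | CC(=O)CC[C@H]1[C@H](C(=C)C/C=C\I)CO[C@@]1([C@H](O)CC=C(C)C)CO[Si](C)(C)C(C)(C)C
F6 | step 15 | 4-[(2R,3S,4R)-2-[(tert-butyldimethylsilyloxy)methyl]-4-[(4Z)-5-iodopenta-1,4-dien-2-yl]-2-[(1E)-4-methylpenta-1,3-dien-1-yl]oxolan-3-yl]butan-2-one | CC(=O)CC[C@H]1[C@H](C(=C)C/C=C\I)CO[C@@]1(/C=C/C=C(C)C)CO[Si](C)(C)C(C)(C)C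
F7 | step 15 | tert-butyldimethylsilyl ether at C16 of the (3Z,5S,8S,9R,11R,12E) bicyclic carbinol (32 with silyl in place of octadecanoyl) | C=C1C/C=C\[C@@](C)(O)CC[C@H]2[C@H]1CO[C@@]2(/C=C/C=C(C)C)CO[Si](C)(C)C(C)(C)C
F8 | step 15 | (3Z,5S,8S,9R,11R,12E) bicyclic diol (32 without the octadecanoyl group) | C=C1C/C=C\[C@@](C)(O)CC[C@H]2[C@H]1CO[C@@]2(/C=C/C=C(C)C)CO
F9 | step 10 | 4-[(2R,3S,4R)-2-(hydroxymethyl)-2-[(1R)-1-iodo-4-methylpent-3-en-1-yl]-4-[5-(trimethylsilyl)pent-1-en-4-yn-2-yl]oxolan-3-yl]butan-2-one | CC(=O)CC[C@H]1[C@H](C(=C)CC#C[Si](C)(C)C)CO[C@@]1([C@H](I)CC=C(C)C)CO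
F10 | step 10 | [(2R,3S,4R)-2-[(1R)-1-iodo-4-methylpent-3-en-1-yl]-3-(3-oxobutyl)-4-[5-(trimethylsilyl)pent-1-en-4-yn-2-yl]oxolan-2-yl]methyl octadecanoate | CC(=O)CC[C@H]1[C@H](C(=C)CC#C[Si](C)(C)C)CO[C@@]1([C@H](I)CC=C(C)C)COC(=O)CCCCCCCCCCCCCCCCC
F11 | step 10 | [(2R,3S,4R)-2-[(1E)-4-methylpenta-1,3-dien-1-yl]-3-(3-oxobutyl)-4-[5-(trimethylsilyl)pent-1-en-4-yn-2-yl]oxolan-2-yl]methyl octadecanoate | CC(=O)CC[C@H]1[C@H](C(=C)CC#C[Si](C)(C)C)CO[C@@]1(/C=C/C=C(C)C)COC(=O)CCCCCCCCCCCCCCCCC
F12 | step 10 | [(2R,3S,4R)-4-(5-iodopent-1-en-4-yn-2-yl)-2-[(1E)-4-methylpenta-1,3-dien-1-yl]-3-(3-oxobutyl)oxolan-2-yl]methyl octadecanoate | CC(=O)CC[C@H]1[C@H](C(=C)CC#CI)CO[C@@]1(/C=C/C=C(C)C)COC(=O)CCCCCCCCCCCCCCCCC
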